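**Plan**

1. Retrosynthesis: after unmasking of the two phenols (last step), the carbocycle is cut in one stroke at C6–C7 (ring ketone to the phenyl-bearing carbon) and at C4–C5 (aryl-bearing carbon to the enol carbon). C5–C6 leaves as dimethyl oxalate and the remainder is the γ-ylidenebutenolide 9.
2. Enabling feature: ring atoms C5 (C–OH) and C6 (C=O) are an oxalyl unit lying between the two benzylic ring carbons C4 and C7. In 9, C4 is a CH2 vinylogous to the lactone C2=O through C3a=C3, and C7 is the β-carbon of the enol lactone O1–C7a=C7, a masked benzyl ketone α-carbon. One base-mediated double Claisen event, with transient opening of the lactone ring, can therefore build the whole hydroxy-quinone-methide ring at the correct oxidation level.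
3. Compound 9 is cut further at C7a=C7 (benzaldehyde), at C3–aryl (arylboronic acid) and at C3a–CH2 (benzylzinc reagent), back to 3,4-dibromofuran-2(5H)-one.
4. Forward order: the lactone ring is present from the start and is dressed by two site-selective cross-couplings and a vinylogous aldol condensation; the six-membered ring is then closed by the oxalate annulation; demethylation ends the route.
5. Stereochemistry: the target has no stereocentre and no configurable double bond. The Z-benzylidene geometry of 9 (thermodynamic control in step 3) is the only stereo-element on the way and is erased in step 4.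

Key step: step 4

Remark: atom numbers (O1, C2 … C7a) are those of the benzofuran skeleton of the target; the phenols travel as methyl ethers because a para-phenoxide would suppress the benzylic deprotonation needed in step 4.

**Route**

Step 1
Reactants: 1 3,4-dibromofuran-2(5H)-one; 2 (4-methoxybenzyl)zinc chloride (solution in THF)
Product: 3 3-bromo-4-(4-methoxybenzyl)furan-2(5H)-one
Conditions: Pd(PPh3)4 (5 mol %), THF, 0 °C to rt
Reagents that add atoms: none
Why: Site-selective Negishi coupling; the C4 bromide is the β-halide of an enoate (a vinylogous acyl bromide) and should add to zerovalent palladium much faster than the C3 bromide, as is known for cross-couplings of 3,4-dihalobutenolides, and the benzylzinc reagent is too weakly basic to enolise the lactone.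

Step 2
Reactants: 3 3-bromo-4-(4-methoxybenzyl)furan-2(5H)-one; 4 (4-methoxyphenyl)boronic acid
Product: 5 4-(4-methoxybenzyl)-3-(4-methoxyphenyl)furan-2(5H)-one
Conditions: Pd(OAc)2 (5 mol %), SPhos (10 mol %), K3PO4, degassed toluene/H2O, 80 °C
Reagents that add atoms: none
Why: Suzuki–Miyaura coupling of the remaining α-bromoenoate with an electron-rich arylboronic acid; the bulky biarylphosphine should cope with the tetrasubstituted alkene and the mild phosphate base should leave the lactone closed.

Step 3
Reactants: 5 4-(4-methoxybenzyl)-3-(4-methoxyphenyl)furan-2(5H)-one; 6 benzaldehyde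
Product: 9 (5Z)-5-benzylidene-4-(4-methoxybenzyl)-3-(4-methoxyphenyl)furan-2(5H)-one, via silyloxyfuran 7 (not isolated), via silylated aldol adduct 8 (not isolated)
Conditions: TBSOTf, iPr2NEt, CH2Cl2, 0 °C to rt; then DBU, rt
Reagents that add atoms: none
Why: One-pot vinylogous Mukaiyama aldol reaction and β-elimination, a sequence established for 4-benzylbutenolides; silylation should occur at the ring γ-carbon to give the aromatic 2-silyloxyfuran 7 (not the exocyclic dienol ether), which attacks the aldehyde at C5, and DBU then eliminates silanol (E1cB) to the thermodynamically preferred Z-benzylidene lactone.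

Step 4
Reactants: 9 (5Z)-5-benzylidene-4-(4-methoxybenzyl)-3-(4-methoxyphenyl)furan-2(5H)-one; 10 dimethyl oxalate
Product: 14 5-hydroxy-3,4-bis(4-methoxyphenyl)-7-phenyl-1-benzofuran-2,6-dione, via oxalylated butenolide enolate 11 (not isolated), via ring-opened keto diester 12 (not isolated), via cyclised methyl ester 13 (not isolated)
Conditions: NaH (4 equiv), THF, 0 °C; then 10 (3 equiv), 0 to 50 °C; then 2 M HCl; AcOH, TsOH (cat.), 60 °C
Reagents that add atoms: none
Why: Proposed new method: NaH removes a proton from the benzylic CH2 of 9 (C4, vinylogous to the lactone C=O through C3a=C3) and the dienolate undergoes Claisen C-acylation by dimethyl oxalate at that carbon (C4–C5; an adduct at C3 is non-enolisable and reverts) to give the enolate of 11; the methoxide released, which appears only when no neutral 9 is left, opens the enol lactone to the benzyl ketone enolate 12, whose carbon C7 attacks the oxalyl ester (C6–C7) in a 6-exo-trig Dieckmann closure of the carbocycle to 13, and acid then re-forms the lactone ring by 5-exo-trig attack of the C7a enol oxygen on the Z-disposed methyl ester with loss of methanol. The closest known reaction types are the double Claisen annulation of dialkyl oxalates onto vicinal bis(arylmethyl) compounds (1,2-phenylenediacetic esters, dibenzyl ketone), the γ-oxalylation of crotonates, and the methoxide-induced opening of γ-ylidenebutenolides followed by Dieckmann closure. No stereocentre is formed, and the geometry of the C3a=C3 bond is not critical because it can equilibrate through the delocalised enolates before the lactone traps the Z form. The selectivity required is closure of C7 onto C6 (six-membered ring) and not onto the lactone-derived ester C2 (five-membered ring, the cyclopent-4-ene-1,3-dione rearrangement of ylidenebutenolides); the substrate should secure it because in the enolate of 12 the charge at C4 is delocalised through C3a=C3 into the C2 carbonyl and deactivates it, whereas C6 is only cross-conjugated and stays electrophilic, and because 9 is fully deprotonated before any methoxide exists. The annulated product is a vinylogous acid held as its salt, which should pull both reversible condensations forward.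

Step 5
Reactants: 14 5-hydroxy-3,4-bis(4-methoxyphenyl)-7-phenyl-1-benzofuran-2,6-dione
Product: 15 peniophorin, 5-hydroxy-3,4-bis(4-hydroxyphenyl)-7-phenyl-1-benzofuran-2,6-dione
Conditions: BBr3 (6 equiv), CH2Cl2, −78 °C to rt; then H2O
Reagents that add atoms: none
Why: Lewis-acid O-demethylation of the two aryl methyl ethers with BBr3; the lactone and the boron-chelated hydroxyenone should survive the cold, non-basic conditions, as with other arylated butenolide and hydroxyquinone pigments.

**Compound list**

1 | 3,4-dibromofuran-2(5H)-one | O=C1OCC(Br)=C1Br | starting material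
2 | (4-methoxybenzyl)zinc chloride | COc1ccc(C[Zn]Cl)cc1 | starting material
3 | 3-bromo-4-(4-methoxybenzyl)furan-2(5H)-one | COc1ccc(CC2=C(Br)C(=O)OC2)cc1 | intermediate
4 | (4-methoxyphenyl)boronic acid | COc1ccc(B(O)O)cc1 | starting material
5 | 4-(4-methoxybenzyl)-3-(4-methoxyphenyl)furan-2(5H)-one | COc1ccc(CC2=C(c3ccc(OC)cc3)C(=O)OC2)cc1 | intermediate
6 | benzaldehyde | O=Cc1ccccc1 | starting material
7 | tert-butyl{[4-(4-methoxybenzyl)-3-(4-methoxyphenyl)furan-2-yl]oxy}dimethylsilane | COc1ccc(Cc2coc(O[Si](C)(C)C(C)(C)C)c2-c2ccc(OC)cc2)cc1 | intermediate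
8 | 5-{[tert-butyl(dimethyl)silyl]oxy(phenyl)methyl}-4-(4-methoxybenzyl)-3-(4-methoxyphenyl)furan-2(5H)-one (mixture of racemic diastereomers, both eliminated) | COc1ccc(CC2=C(c3ccc(OC)cc3)C(=O)OC2C(O[Si](C)(C)C(C)(C)C)c2ccccc2)cc1 | intermediate
9 | (5Z)-5-benzylidene-4-(4-methoxybenzyl)-3-(4-methoxyphenyl)furan-2(5H)-one | COc1ccc(CC2=C(c3ccc(OC)cc3)C(=O)O/C2=C\c2ccccc2)cc1 | intermediate
10 | dimethyl oxalate | COC(=O)C(=O)OC | starting material
11 | methyl 3-[(2Z)-2-benzylidene-4-(4-methoxyphenyl)-5-oxo-2,5-dihydrofuran-3-yl]-3-(4-methoxyphenyl)-2-oxopropanoate (racemic, present as its sodium enolate) | COC(=O)C(=O)C(c1ccc(OC)cc1)C1=C(c2ccc(OC)cc2)C(=O)O/C1=C\c1ccccc1 | intermediate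
12 | dimethyl (2Z)-2,4-bis(4-methoxyphenyl)-5-oxo-3-(phenylacetyl)hex-2-enedioate (racemic, present as its sodium salt) | COC(=O)/C(c1ccc(OC)cc1)=C(\C(=O)Cc1ccccc1)C(c1ccc(OC)cc1)C(=O)C(=O)OC | intermediate
13 | methyl (2Z)-[2,5-dihydroxy-6-(4-methoxyphenyl)-4-oxo-3-phenylcyclohexa-2,5-dien-1-ylidene](4-methoxyphenyl)acetate (present as its sodium salt) | COC(=O)/C(c1ccc(OC)cc1)=C1\C(O)=C(c2ccccc2)C(=O)C(O)=C1c1ccc(OC)cc1 | intermediate
14 | 5-hydroxy-3,4-bis(4-methoxyphenyl)-7-phenyl-1-benzofuran-2,6-dione | O=C1OC2=C(c3ccccc3)C(=O)C(O)=C(c3ccc(OC)cc3)C2=C1c1ccc(OC)cc1 | intermediate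
15 | peniophorin, 5-hydroxy-3,4-bis(4-hydroxyphenyl)-7-phenyl-1-benzofuran-2,6-dione | O=C1OC2=C(c3ccccc3)C(=O)C(O)=C(c3ccc(O)cc3)C2=C1c1ccc(O)cc1 | target

**Count**

Total steps: 5. Longest linear sequence: 5 steps (1 → 3 → 5 → 9 → 14 → 15).

**Steps most likely to fail**

Step 4 (proposed new method). The enolate set free on opening of the lactone may close on the lactone-derived ester and not on the oxalyl ester (five-ring Dieckmann closure, acyl migration from oxygen to C7). Alternatively, the dienolate of 9 may fragment through a ketene before it is acylated. The fallback keeps the lactone closed, lowers the oxidation level of the two-carbon unit and reverses the polarity at C7; it uses known reaction types, sets out from 9 and comes back to the route at 14. Claisen acylation of the dienolate of 9 (NaH, THF, 0 °C) with methyl dimethoxyacetate at the benzylic carbon should give (5Z)-5-benzylidene-4-[3,3-dimethoxy-1-(4-methoxyphenyl)-2-oxopropyl]-3-(4-methoxyphenyl)furan-2(5H)-one F1. Warm aqueous acid (HCl in AcOH) should unmask the aldehyde, which is attacked by the benzylidene carbon of the intact enol lactone (Prins-type six-ring closure); loss of a proton and tautomerisation should give the benzenoid leuco compound 5,6-dihydroxy-3,4-bis(4-methoxyphenyl)-7-phenyl-1-benzofuran-2(3H)-one F2 (racemic). Oxidation of F2 in air or with Ag2O should give the quinone methide 14.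

Step 5. Bromide may add to the electrophilic quinone methide, the Lewis acid may degrade it, or ether cleavage may stall because boron is sequestered by the hydroxyenone chelate. The fallback demethylates at the benzenoid oxidation level; it sets out from 14 and comes back at 15. Reduction of 14 with Na2S2O4 in aqueous THF should give the leuco compound F2 already described in the fallback for step 4. BBr3 in CH2Cl2 should then cleave the methyl ethers of this robust aromatic lactone to 5,6-dihydroxy-3,4-bis(4-hydroxyphenyl)-7-phenyl-1-benzofuran-2(3H)-one F3 (racemic), and oxidation in air or with Ag2O should give 15.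

Step 1. Site selection between the two bromides may be lost (second coupling at C3), and the benzylzinc reagent may homocouple or be protonated. The fallback sets out from benzylzinc reagent 2, couples it with a partner that carries a single leaving group, and comes back to the route at 5, so that 1, 3 and boronic acid 4 are bypassed. Tandem transesterification and Dieckmann condensation of methyl (4-methoxyphenyl)acetate with methyl glycolate (KOtBu, DMF) should give 4-hydroxy-3-(4-methoxyphenyl)furan-2(5H)-one F4. Tf2O and Et3N should convert it into 4-(4-methoxyphenyl)-5-oxo-2,5-dihydrofuran-3-yl trifluoromethanesulfonate F5, and Negishi coupling of F5 with 2 (Pd(PPh3)4, THF) should give 5.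

**Further compounds**

F1 | step 4 | (5Z)-5-benzylidene-4-[3,3-dimethoxy-1-(4-methoxyphenyl)-2-oxopropyl]-3-(4-methoxyphenyl)furan-2(5H)-one | COC(OC)C(=O)C(c1ccc(OC)cc1)C1=C(c2ccc(OC)cc2)C(=O)O/C1=C\c1ccccc1
F2 | step 4 | 5,6-dihydroxy-3,4-bis(4-methoxyphenyl)-7-phenyl-1-benzofuran-2(3H)-one | O=C1Oc2c(-c3ccccc3)c(O)c(O)c(-c3ccc(OC)cc3)c2C1c1ccc(OC)cc1
F3 | step 5 | 5,6-dihydroxy-3,4-bis(4-hydroxyphenyl)-7-phenyl-1-benzofuran-2(3H)-one | O=C1Oc2c(-c3ccccc3)c(O)c(O)c(-c3ccc(O)cc3)c2C1c1ccc(O)cc1
F4 | step 1 | 4-hydroxy-3-(4-methoxyphenyl)furan-2(5H)-one | COc1ccc(cc1)C1=C(O)COC1=O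
F5 | step 1 | 4-(4-methoxyphenyl)-5-oxo-2,5-dihydrofuran-3-yl trifluoromethanesulfonate | COc1ccc(cc1)C1=C(OS(=O)(=O)C(F)(F)F)COC1=O
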